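Abietane numbering is used throughout: ring B is C5–C10, ring C is C8, C9, C11–C14, C1–C3 is the ester chain and C20 the methyl group on C10.

## The problem

The target is a ring-A-seco abietane. A cyclohexenone (C7 ketone, C8=C9) is fused to a fully substituted 12-hydroxy-13-isopropyl-11,14-benzoquinone; C10 carries a methyl group and the C1–C3 methyl propanoate chain, and C5 carries an isopropenyl group. There are only two stereocentres, the quaternary C10 and its neighbour C5, with the chain trans to isopropenyl. Because they are adjacent, an existing C5 centre can direct the construction of C10 by enolate alkylation, and neither can epimerize afterwards (C5 is β to the C7 carbonyl, C10 has no hydrogen). The real difficulty is building a hexasubstituted, highly oxidized ring C next to a quaternary carbon and reaching the oxidation pattern at C7, C11, C12 and C14 without damaging sensitive groups. These are the isopropenyl group (lost to strong acid, electrophilic oxidants or hydrogenation; acid-induced migration of the alkene would also erase C5), the nucleophile-sensitive quinone with its acidic vinylogous-acid hydroxyl, and the methyl ester (incompatible with organometallic reagents and hydroxide). The enabling feature is that C14 is a carbon substituent of C8. In a ring-B enone with a methyl group (C14) on C8 and a 1,3-diketone chain (C11–C13) on C9, the methyl is γ to the C11 carbonyl through C8=C9, is held cis to the chain, and lies six atoms from the C13 carbonyl, so one vinylogous aldol bond (C13–C14) closes ring C and aromatization follows. The ten carbons C5–C10, C14 and isopropenyl of that enone are those of (R)-carvone after a 1,3-carbonyl transposition, which also supplies C5 in the correct absolute configuration.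

## Retrosynthesis

**Ester.** Target 20 is cut at the ester O–CH3 bond to acid 19. Making the ester last keeps it out of every basic, nucleophilic or organometallic step. The forward reaction must alkylate the carboxylate selectively beside the acidic 12-hydroxyl.

**Chain oxidation level.** Acid 19 is traced to silyl ether 16, which carries C3 as a protected primary alcohol. A silyl ether survives acetylide addition, chromate oxidation and alkoxide, and can be converted to the acid in one acidic chromate operation. The forward step must spare the isopropenyl group and the hydroxyquinone.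

**C12–O bond.** Hydroxyquinone 16 is cut at C12–O to quinone 14 by way of epoxide 15. Carrying the C12 oxygen through ring formation would need a 2-oxygenated 1,3-diketone, which is much harder to make than the parent diketone. The forward steps need a nucleophilic epoxidation that ignores the isopropenyl group, and an epoxide-to-enol isomerization under base, since strong acid is excluded.

**C14=O.** Quinone 14 is cut at the C14 oxygen to phenol 13, whose para position (C14) is free. This is a standard phenol-to-para-quinone oxidation.

**C13–C14 bond (key cut).** Phenol 13 is cut at C13–C14, with the C13 oxygen returned, to triketone 11. Cuts at C9–C11 or C8–C14 would need an organometallic at a ring-B carbon flanked by the quaternary C10; here every ring-C carbon is already attached and only one bond has to form. The precursor is monocyclic with an acyclic chain. The forward reaction must make C14 the nucleophile and C13 the electrophile, and no others.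

**C11 oxygen.** Triketone 11 is traced to ene-ynedione 9: the C11 carbonyl comes from hydration of the C11≡C12 alkyne. Masking the diketone as an ynone avoids carrying an acidic, chelating 1,3-diketone through the chromate step. The forward reaction must put the oxygen on C11, which the ynone polarization provides.

**C9–C11 bond and carbonyl transposition.** Ynedione 9 is traced through diol 7 to ketone 5 and alkynol 6. The C9–C11 bond is made by acetylide addition to the carvone carbonyl (which becomes C9). An oxidative 1,3-transposition then moves the oxygen to C7 and the alkene to C8=C9, so the carvone 2-methyl becomes C14 on the enone α-carbon. This fixes the carvone mapping and adds all of C11–C13 with the isopropyl group in one fragment.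

**C10–C20 and C10–C1 bonds.** Ketone 5 is cut to 6-methylcarvone 3 and iodide 4, and 3 to carvone 1 and iodomethane 2. The order matters: methyl first, chain second, so that the chain enters anti to the isopropenyl group and ends trans to it. Doing this at the start of the route means C10 is never formed on a congested late intermediate.

## Roads not taken

**Alternative 1:** The cut is through ring B at C9–C10 and C5–C6. A catalytic enantioselective Diels–Alder reaction of aminosiloxydiene A1 with dienal A2 under a chiral Lewis acid would give cyclohexene A3.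
- Merits: both stereocentres and the quaternary carbon come from achiral materials in one catalytic step. The methyl/isopropenyl relationship is fixed stereospecifically by the E geometry of A2. Either enantiomer is accessible.
- Weak points: A2 is a β-substituted α-methyl enal, a sluggish dienophile that is itself a diene, and A1 is acid-labile and not an obvious partner for a strong Lewis acid. A3 contains none of ring C: after amine elimination, C14, C11–C13 and the isopropyl group must all still be attached at C8 and C9, and the formyl group must be homologated by two carbons.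
- Comparison: this road is better in not relying on substrate-controlled alkylation of a hindered enolate. The chosen plan sets against it that carvone already delivers C14 and the carbonyl handle for C9, so ring C needs one C–C bond to the ring and one ring closure. Both enantiomers of carvone are also inexpensive.

**Alternative 2:** The cut is at C9–C11 in the key step, with C8–C14 made just before. Ring B would come from (+)-verbenone A4 (conjugate addition for C10, cyclobutane opening for the isopropenyl group). Its C8 vinyl organometallic would be added to a cyclobutenedione to give cyclobutenone A5. Thermolysis opens A5 to a dienylketene whose six-electron electrocyclization gives hydroquinone A6.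
- Merits: ring C arrives with all four substituents and all three oxygens (C11, C12, C14), so the end game is only oxidation and unmasking. In oxidation-state economy this is better than the chosen plan, which spends three steps (phenol oxidation, epoxidation, isomerization) to reach the same ring.
- Weak points: A5 needs a ring-B vinyl nucleophile at C8 between an oxygenated C7 and the quaternary C10, reached from A4 only after several adjustments. Addition to an unsymmetrical cyclobutenedione poses a regiochemical problem. C7 still needs a late oxidation, and the 12-methyl ether must be cleaved beside the methyl ester.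
- Comparison: the chosen plan sets against it a much shorter route to its cyclization precursor (five steps from carvone), no regiochemical choice in assembling ring C, and the C7 ketone in place from the start.

**Alternative 3:** The cut is at three bonds, C11–C12, C13–C14 and C14–C8. A Dötz benzannulation of the ring-B alkenyl(methoxy)carbene complex A7 with alkyne A8, with C14 supplied by a carbonyl ligand, would give phenol A9.
- Merits: three bonds and the ring form in one convergent step. The terminal alkyne reliably places isopropyl next to the new hydroxyl. The 11,14-dioxygenation leads to the quinone by oxidative demethylation.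
- Weak points: the stoichiometric chromium carbene must be made from a C9 vinyl anion beside the quaternary C10, and that congestion favours side paths of the benzannulation. C7 again needs oxidation. C12 is unoxygenated, so the same late hydroxylation as in the chosen plan remains.
- Comparison: this road is equal on the C12 problem and better in convergence. The chosen plan sets against it that no organometallic is needed at the hindered C9 and that ring C closes from carbons already in place. It must be admitted that the chosen plan itself uses stoichiometric hexavalent chromium twice.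

Key step: step 6

Assumption: alkynol 6 is used as the racemate because its carbinol carbon becomes the C13 carbonyl, and iodide 4 is taken in place of the corresponding bromide as the better electrophile for a quaternary alkylation.

## Route

Step 1
Reactants: 1 (R)-(−)-carvone; 2 iodomethane
Product: 3 (5R)-2,6-dimethyl-5-(prop-1-en-2-yl)cyclohex-2-en-1-one (6-methylcarvone; mixture of C6 epimers)
Conditions: LiN(i-Pr)2, THF, −78 °C; MeI, −78 → 0 °C
Reagents that add atoms: iodomethane (2), CI
Why: Kinetic α′-deprotonation of the enone gives the cross-conjugated lithium enolate, which is C-methylated (enolate alkylation); the new centre forms as an epimer mixture, which does not matter because it is re-enolized in step 2.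

Step 2
Reactants: 3 6-methylcarvone; 4 tert-butyl(3-iodopropoxy)dimethylsilane
Product: 5 (5S,6S)-6-[3-(tert-butyldimethylsilyloxy)propyl]-2,6-dimethyl-5-(prop-1-en-2-yl)cyclohex-2-en-1-one (chain trans and methyl cis to isopropenyl)
Conditions: LiN(i-Pr)2, THF, −78 → 0 °C; HMPA, 4, −78 °C → rt
Reagents that add atoms: tert-butyl(3-iodopropoxy)dimethylsilane (4), CC(C)(C)[Si](C)(C)OCCCI
Why: Enolate alkylation forming the quaternary carbon; the electrophile should approach the tetrasubstituted enolate on the face anti to the adjacent isopropenyl group, as is usual for 6-methylcarvone, so the chain ends trans to isopropenyl and C10 is set by C5. HMPA is added to make the hindered enolate reactive towards the unactivated primary iodide.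

Step 3
Reactants: 5 ketone; 6 4-methylpent-1-yn-3-ol (racemic)
Product: 7 (5S,6S)-6-[3-(tert-butyldimethylsilyloxy)propyl]-1-(3-hydroxy-4-methylpent-1-yn-1-yl)-2,6-dimethyl-5-(prop-1-en-2-yl)cyclohex-2-en-1-ol (mixture at both carbinol carbons)
Conditions: 6, n-BuLi (2 equiv per 6), THF, −78 → 0 °C; then 5, −78 °C → rt; H2O
Reagents that add atoms: 4-methylpent-1-yn-3-ol (6), C#CC(O)C(C)C
Why: 1,2-Addition of a lithium acetylide (alkynol dianion) to a hindered enone carbonyl that cannot enolize towards the quaternary carbon, a reaction well known for 2,6,6-trisubstituted cyclohexenones; both new carbinol centres form as mixtures and are destroyed in step 4.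

Step 4
Reactants: 7 diol
Product: 9 (4S,5S)-4-[3-(tert-butyldimethylsilyloxy)propyl]-2,4-dimethyl-3-(4-methyl-3-oxopent-1-yn-1-yl)-5-(prop-1-en-2-yl)cyclohex-2-en-1-one, via hydroxy ynone 8 (not isolated)
Conditions: (C5H5NH)[CrO3Cl] (excess), 4 Å molecular sieves, CH2Cl2, rt
Reagents that add atoms: pyridinium chlorochromate (C5H5NH)[CrO3Cl], [O-][Cr](=O)(=O)Cl.c1cc[nH+]cc1
Why: Dauben–Michno oxidative 1,3-transposition: the chromate ester of the tertiary allylic alcohol shifts its oxygen to the unhindered allylic terminus and is oxidized there, placing the ketone at C7 and the alkene at C8=C9 (the C7 oxygen comes from the chromate). The same reagent oxidizes the secondary propargylic alcohol to the ynone, so one operation gives 9; the silyl ether and isopropenyl group tolerate this reagent.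

Step 5
Reactants: 9 ene-ynedione
Product: 11 (4S,5S)-4-[3-(tert-butyldimethylsilyloxy)propyl]-2,4-dimethyl-3-(4-methyl-3-oxopentanoyl)-5-(prop-1-en-2-yl)cyclohex-2-en-1-one (triketone; side chain largely enolized), via enaminone 10 (not isolated)
Conditions: Et2NH, EtOH, 0 °C → rt; then 10% aq. oxalic acid, THF, rt
Reagents that add atoms: water, O
Why: Conjugate addition of the amine to the ynone at the carbon β to the isobutyryl carbonyl (C11) gives vinylogous amide 10, and mild acid hydrolysis leaves the oxygen on C11 (net ynone hydration to a 1,3-diketone); the directly attached acyl group polarizes the alkyne more strongly than the vinylogous ring ketone, and brief aqueous oxalic acid should spare the silyl ether.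

Step 6
Reactants: 11 triketone
Product: 13 (3S,4S)-4-[3-(tert-butyldimethylsilyloxy)propyl]-5-hydroxy-4-methyl-7-(propan-2-yl)-3-(prop-1-en-2-yl)-3,4-dihydronaphthalen-1(2H)-one (11-hydroxy-13-isopropyl arene with the C7 ketone), via aldol adduct 12 (not isolated)
Conditions: KOt-Bu, t-BuOH/THF, rt → 50 °C, argon; AcOH
Reagents that add atoms: none
Why: The base first holds the diketone as its enolate, but proton transfer in t-BuOH gives access to the tautomeric dienolate in which C11 is a ketone γ-deprotonated through C8=C9 at the C14 methyl; C14 then adds to the C13 ketone (intramolecular vinylogous aldol) to give aldolate 12. E1cB loss of the C13 oxygen across C12–C13 and tautomerization of the resulting cross-conjugated dienone give the C11 phenoxide, so the sequence ends in an irreversible aromatization. The closest known reaction type is the aldol cyclization–aromatization of poly-β-carbonyl chains and of enediones with 1,3-diketone side chains to phenols. Ring C closes in a 6-(enolendo)-exo-trig mode with respect to the dienolate, which is favoured, and C14 and the chain are held cis on C8=C9, so the reacting ends are preorganized. No stereocentre is formed, and C5 (β to the C7 ketone) and C10 (quaternary) cannot be scrambled by enolization. The step needs site selectivity among three nucleophilic carbons (C14, C6, C12) and three carbonyls (C13, C11, C7): C12 onto C7 would require a bridgehead alkene, C6 onto C13 or C11 gives strained bridged aldols that revert, and addition of the enol oxygen to C8 is a reversible oxa-Michael reaction, whereas only C14 onto C13 gives an unstrained six-membered ring that aromatizes. Argon is needed because the dienolate and phenoxide are air-sensitive; the silyl ether and isopropenyl group are inert to alkoxide.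

Step 7
Reactants: 13 phenol
Product: 14 (3S,4S)-4-[3-(tert-butyldimethylsilyloxy)propyl]-4-methyl-7-(propan-2-yl)-3-(prop-1-en-2-yl)-3,4-dihydronaphthalene-1,5,8(2H)-trione (11,14-quinone with C12–H)
Conditions: (KSO3)2NO, KH2PO4, acetone/H2O, rt
Reagents that add atoms: potassium nitrosodisulfonate (KSO3)2NO, [K+].[K+].[O]N(S(=O)(=O)[O-])S(=O)(=O)[O-]
Why: Teuber oxidation: one nitroxyl radical abstracts the phenolic hydrogen and a second couples at the free para carbon C14, and loss of imidodisulfonate gives the para-quinone; the buffered aqueous medium leaves the isopropenyl group and silyl ether untouched.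

Step 8
Reactants: 14 quinone
Product: 15 12,13-epoxide of 14 (6,7-epoxy-6,7-dihydro derivative in the naphthalene numbering of 14; mixture of epoxide diastereomers)
Conditions: 30% H2O2, Na2CO3, THF/H2O, 0 °C
Reagents that add atoms: hydrogen peroxide, OO
Why: Weitz–Scheffer nucleophilic epoxidation: hydroperoxide adds at the only unsubstituted quinone carbon (C12) and the enolate closes on oxygen; the tetrasubstituted C8=C9 bond is shielded by the quaternary C10, the isopropenyl group is inert to nucleophilic peroxide, and the uncontrolled epoxide configuration is removed in step 9.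

Step 9
Reactants: 15 epoxide
Product: 16 (3S,4S)-4-[3-(tert-butyldimethylsilyloxy)propyl]-6-hydroxy-4-methyl-7-(propan-2-yl)-3-(prop-1-en-2-yl)-3,4-dihydronaphthalene-1,5,8(2H)-trione (12-hydroxy-11,14-quinone)
Conditions: 0.5 M aq. NaOH, THF, 0 °C → rt, argon; then 1 M HCl
Reagents that add atoms: sodium hydroxide, [Na+].[OH-]
Why: Base-induced isomerization of a quinone epoxide that bears a hydrogen, a known route from 2-alkylquinone oxides to 2-alkyl-3-hydroxyquinones: hydroxide opens the epoxide at the secondary, carbonyl-activated C12 and E1cB loss of the C13 oxygen gives the delocalized hydroxyquinone anion as the thermodynamic sink. Alkali is used instead of the usual strong acid because the isopropenyl group would not survive the acid and no ester is present at this stage.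

Step 10
Reactants: 16 hydroxyquinone silyl ether
Product: 19 3-[(1S,2S)-7-hydroxy-1-methyl-4,5,8-trioxo-6-(propan-2-yl)-2-(prop-1-en-2-yl)-1,2,3,4,5,8-hexahydronaphthalen-1-yl]propanoic acid, via primary alcohol 17 (not isolated), via aldehyde 18 (not isolated)
Conditions: CrO3, H2SO4, H2O/acetone, 0 °C → rt
Reagents that add atoms: water, O
Why: Aqueous acidic chromate cleaves the primary silyl ether and oxidizes the freed alcohol through the aldehyde hydrate to the acid in one operation; 12-hydroxy-11,14-quinones and 1,1-disubstituted alkenes are expected to tolerate these dilute, cold conditions.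

Step 11
Reactants: 19 acid; 2 iodomethane
Product: 20 methyl 3-[(1S,2S)-7-hydroxy-1-methyl-4,5,8-trioxo-6-(propan-2-yl)-2-(prop-1-en-2-yl)-1,2,3,4,5,8-hexahydronaphthalen-1-yl]propanoate (target, CNP0308749.1)
Conditions: MeI, KHCO3, DMF, rt
Reagents that add atoms: iodomethane (2), CI
Why: SN2 O-alkylation of the carboxylate; the carboxylate is far more nucleophilic than the delocalized hydroxyquinone anion, which is flanked by the isopropyl group and a carbonyl, so the ester should form selectively at room temperature.

## Compound list

1 | (R)-(−)-carvone, (5R)-2-methyl-5-(prop-1-en-2-yl)cyclohex-2-en-1-one | C=C(C)[C@@H]1CC=C(C)C(=O)C1 | starting material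
2 | iodomethane | CI | starting material
3 | (5R)-2,6-dimethyl-5-(prop-1-en-2-yl)cyclohex-2-en-1-one (mixture of C6 epimers) | C=C(C)[C@@H]1CC=C(C)C(=O)C1C | intermediate
4 | tert-butyl(3-iodopropoxy)dimethylsilane | CC(C)(C)[Si](C)(C)OCCCI | starting material
5 | (5S,6S)-6-[3-(tert-butyldimethylsilyloxy)propyl]-2,6-dimethyl-5-(prop-1-en-2-yl)cyclohex-2-en-1-one | C=C(C)[C@@H]1CC=C(C)C(=O)[C@@]1(C)CCCO[Si](C)(C)C(C)(C)C | intermediate
6 | 4-methylpent-1-yn-3-ol (racemic) | C#CC(O)C(C)C | starting material
7 | (5S,6S)-6-[3-(tert-butyldimethylsilyloxy)propyl]-1-(3-hydroxy-4-methylpent-1-yn-1-yl)-2,6-dimethyl-5-(prop-1-en-2-yl)cyclohex-2-en-1-ol (mixture at C1 and at the side-chain carbinol) | C=C(C)[C@@H]1CC=C(C)C(O)(C#CC(O)C(C)C)[C@@]1(C)CCCO[Si](C)(C)C(C)(C)C | intermediate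
8 | hydroxy ynone: (5S,6S)-6-[3-(tert-butyldimethylsilyloxy)propyl]-1-(4-methyl-3-oxopent-1-yn-1-yl)-2,6-dimethyl-5-(prop-1-en-2-yl)cyclohex-2-en-1-ol | C=C(C)[C@@H]1CC=C(C)C(O)(C#CC(=O)C(C)C)[C@@]1(C)CCCO[Si](C)(C)C(C)(C)C | intermediate (not isolated)
9 | (4S,5S)-4-[3-(tert-butyldimethylsilyloxy)propyl]-2,4-dimethyl-3-(4-methyl-3-oxopent-1-yn-1-yl)-5-(prop-1-en-2-yl)cyclohex-2-en-1-one | C=C(C)[C@@H]1CC(=O)C(C)=C(C#CC(=O)C(C)C)[C@@]1(C)CCCO[Si](C)(C)C(C)(C)C | intermediate
10 | enaminone: (4S,5S)-4-[3-(tert-butyldimethylsilyloxy)propyl]-3-[1-(diethylamino)-4-methyl-3-oxopent-1-en-1-yl]-2,4-dimethyl-5-(prop-1-en-2-yl)cyclohex-2-en-1-one | C=C(C)[C@@H]1CC(=O)C(C)=C(C(=CC(=O)C(C)C)N(CC)CC)[C@@]1(C)CCCO[Si](C)(C)C(C)(C)C | intermediate (not isolated)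
11 | (4S,5S)-4-[3-(tert-butyldimethylsilyloxy)propyl]-2,4-dimethyl-3-(4-methyl-3-oxopentanoyl)-5-(prop-1-en-2-yl)cyclohex-2-en-1-one (triketone) | C=C(C)[C@@H]1CC(=O)C(C)=C(C(=O)CC(=O)C(C)C)[C@@]1(C)CCCO[Si](C)(C)C(C)(C)C | intermediate
12 | aldol adduct: (3S,4S)-4-[3-(tert-butyldimethylsilyloxy)propyl]-7-hydroxy-4-methyl-7-(propan-2-yl)-3-(prop-1-en-2-yl)-3,4,7,8-tetrahydronaphthalene-1,5(2H,6H)-dione (mixture at the carbinol) | C=C(C)[C@@H]1CC(=O)C2=C(C(=O)CC(O)(C(C)C)C2)[C@@]1(C)CCCO[Si](C)(C)C(C)(C)C | intermediate (not isolated)
13 | (3S,4S)-4-[3-(tert-butyldimethylsilyloxy)propyl]-5-hydroxy-4-methyl-7-(propan-2-yl)-3-(prop-1-en-2-yl)-3,4-dihydronaphthalen-1(2H)-one | C=C(C)[C@@H]1CC(=O)c2cc(C(C)C)cc(O)c2[C@@]1(C)CCCO[Si](C)(C)C(C)(C)C | intermediate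
14 | (3S,4S)-4-[3-(tert-butyldimethylsilyloxy)propyl]-4-methyl-7-(propan-2-yl)-3-(prop-1-en-2-yl)-3,4-dihydronaphthalene-1,5,8(2H)-trione | C=C(C)[C@@H]1CC(=O)C2=C(C(=O)C=C(C(C)C)C2=O)[C@@]1(C)CCCO[Si](C)(C)C(C)(C)C | intermediate
15 | 6,7-epoxide of 14 (epoxide on the two quinone carbons bearing H and isopropyl; mixture of epoxide diastereomers) | C=C(C)[C@@H]1CC(=O)C2=C(C(=O)C3OC3(C(C)C)C2=O)[C@@]1(C)CCCO[Si](C)(C)C(C)(C)C | intermediate
16 | (3S,4S)-4-[3-(tert-butyldimethylsilyloxy)propyl]-6-hydroxy-4-methyl-7-(propan-2-yl)-3-(prop-1-en-2-yl)-3,4-dihydronaphthalene-1,5,8(2H)-trione | C=C(C)[C@@H]1CC(=O)C2=C(C(=O)C(O)=C(C(C)C)C2=O)[C@@]1(C)CCCO[Si](C)(C)C(C)(C)C | intermediate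
17 | primary alcohol: (3S,4S)-6-hydroxy-4-(3-hydroxypropyl)-4-methyl-7-(propan-2-yl)-3-(prop-1-en-2-yl)-3,4-dihydronaphthalene-1,5,8(2H)-trione | C=C(C)[C@@H]1CC(=O)C2=C(C(=O)C(O)=C(C(C)C)C2=O)[C@@]1(C)CCCO | intermediate (not isolated)
18 | aldehyde: 3-[(1S,2S)-7-hydroxy-1-methyl-4,5,8-trioxo-6-(propan-2-yl)-2-(prop-1-en-2-yl)-1,2,3,4,5,8-hexahydronaphthalen-1-yl]propanal | C=C(C)[C@@H]1CC(=O)C2=C(C(=O)C(O)=C(C(C)C)C2=O)[C@@]1(C)CCC=O | intermediate (not isolated)
19 | 3-[(1S,2S)-7-hydroxy-1-methyl-4,5,8-trioxo-6-(propan-2-yl)-2-(prop-1-en-2-yl)-1,2,3,4,5,8-hexahydronaphthalen-1-yl]propanoic acid | C=C(C)[C@@H]1CC(=O)C2=C(C(=O)C(O)=C(C(C)C)C2=O)[C@@]1(C)CCC(=O)O | intermediate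
20 | methyl 3-[(1S,2S)-7-hydroxy-1-methyl-4,5,8-trioxo-6-(propan-2-yl)-2-(prop-1-en-2-yl)-1,2,3,4,5,8-hexahydronaphthalen-1-yl]propanoate | C=C(C)[C@@H]1CC(=O)C2=C(C(=O)C(O)=C(C(C)C)C2=O)[C@@]1(C)CCC(=O)OC | target

## Step count and risks

Total: 11 steps. Longest linear sequence: 11 steps from (R)-carvone 1; compounds 2, 4 and 6 are commercial.

**Step 6 (key step).** The diketone enolate is the dominant anion, so γ-enolization at C14 may be slow, and the material may rest in the reversible oxa-Michael adduct or suffer retro-Claisen cleavage of the diketone before it cyclizes.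
Fallback: starting from 11, exhaustive silylation (TMSOTf, Et3N, CH2Cl2) should give the tris(trimethylsilyl) trienol ether F1. Heating in toluene at about 110 °C should bring about six-electron electrocyclization across C14=C8–C9=C11–C12=C13 and loss of trimethylsilanol, giving the aryl silyl ether F2. K2CO3 in MeOH then removes the two trimethylsilyl groups, leaves the tert-butyldimethylsilyl ether, and returns to 13.

**Step 2.** C-alkylation of the hindered tetrasubstituted enolate by an unactivated primary iodide may be slow, allowing O-alkylation or proton transfer to the extended enolate to compete.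
Fallback: starting from 3, alkylation with allyl bromide (LiN(i-Pr)2, THF) is fast with the same facial preference and gives (5S,6S)-6-allyl-2,6-dimethyl-5-(prop-1-en-2-yl)cyclohex-2-en-1-one F3. Hydroboration of the monosubstituted alkene with disiamylborane and oxidation with NaBO3 gives the primary alcohol F4; this reagent discriminates against the 1,1-disubstituted isopropenyl group and the hindered ketone. Silylation (TBSCl, imidazole) returns to 5.

**Step 4.** Once the propargylic alcohol is oxidized, the electron-poor ynone substituent and the neighbouring quaternary carbon may retard chromate ester formation and the allylic shift, so the transposition stalls and the material degrades on long exposure.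
Fallback: starting from 5, addition of HC≡CMgBr gives the ethynyl carbinol F5. Transposition with (C5H5NH)[CrO3Cl] on this electronically unbiased alkyne gives the 3-ethynyl enone F6. Acyl Sonogashira coupling with 2-methylpropanoyl chloride (PdCl2(PPh3)2, CuI, Et3N) returns to 9.

**Step 9.** Hydroxide may attack a quinone carbonyl instead of C12, leading to ring contraction or cleavage of the electron-poor epoxy-enetrione.
Fallback: starting from 14, oxidative conjugate amination with dimethylamine (EtOH, air) at the free C12 position gives the 12-(dimethylamino)quinone F7. Hydrolysis of this vinylogous amide with dilute aqueous NaOH (addition–elimination) followed by acidification returns to 16 without passing through the epoxide.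

**Step 11.** Competing O-methylation of the hydroxyquinone would give over-alkylated material.
Fallback: starting from 16, acetylation (Ac2O, pyridine) gives the 12-acetate F8. CrO3/H2SO4 in aqueous acetone converts the silyl ether into the acid F9, and MeI/KHCO3 gives the methyl ester acetate F10. Brief K2CO3 in MeOH at 0 °C cleaves only the vinylogous anhydride and arrives at 20.

## Further compounds

F1 | step 6 | tris(trimethylsilyl) trienol ether of 11 (silyloxy groups on C7, C11 and C13; alkenes C6=C7, C8=C14, C9=C11, C12=C13) | C=C(C)[C@@H]1C=C(O[Si](C)(C)C)C(=C)C(=C(O[Si](C)(C)C)C=C(O[Si](C)(C)C)C(C)C)[C@@]1(C)CCCO[Si](C)(C)C(C)(C)C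
F2 | step 6 | aryl trimethylsilyl ether of 13 with the C7 ketone as its trimethylsilyl dienol ether | C=C(C)[C@@H]1C=C(O[Si](C)(C)C)c2cc(C(C)C)cc(O[Si](C)(C)C)c2[C@@]1(C)CCCO[Si](C)(C)C(C)(C)C
F3 | step 2 | (5S,6S)-2,6-dimethyl-6-(prop-2-en-1-yl)-5-(prop-1-en-2-yl)cyclohex-2-en-1-one | C=C(C)[C@@H]1CC=C(C)C(=O)[C@@]1(C)CC=C
F4 | step 2 | (5S,6S)-6-(3-hydroxypropyl)-2,6-dimethyl-5-(prop-1-en-2-yl)cyclohex-2-en-1-one | C=C(C)[C@@H]1CC=C(C)C(=O)[C@@]1(C)CCCO
F5 | step 4 | (5S,6S)-6-[3-(tert-butyldimethylsilyloxy)propyl]-1-ethynyl-2,6-dimethyl-5-(prop-1-en-2-yl)cyclohex-2-en-1-ol (mixture at C1) | C=C(C)[C@@H]1CC=C(C)C(O)(C#C)[C@@]1(C)CCCO[Si](C)(C)C(C)(C)C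
F6 | step 4 | (4S,5S)-4-[3-(tert-butyldimethylsilyloxy)propyl]-3-ethynyl-2,4-dimethyl-5-(prop-1-en-2-yl)cyclohex-2-en-1-one | C=C(C)[C@@H]1CC(=O)C(C)=C(C#C)[C@@]1(C)CCCO[Si](C)(C)C(C)(C)C
F7 | step 9 | (3S,4S)-4-[3-(tert-butyldimethylsilyloxy)propyl]-6-(dimethylamino)-4-methyl-7-(propan-2-yl)-3-(prop-1-en-2-yl)-3,4-dihydronaphthalene-1,5,8(2H)-trione | C=C(C)[C@@H]1CC(=O)C2=C(C(=O)C(N(C)C)=C(C(C)C)C2=O)[C@@]1(C)CCCO[Si](C)(C)C(C)(C)C
F8 | step 11 | 12-acetate of 16 (enol acetate on the hydroxyquinone) | C=C(C)[C@@H]1CC(=O)C2=C(C(=O)C(OC(C)=O)=C(C(C)C)C2=O)[C@@]1(C)CCCO[Si](C)(C)C(C)(C)C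
F9 | step 11 | 12-acetate of acid 19 | C=C(C)[C@@H]1CC(=O)C2=C(C(=O)C(OC(C)=O)=C(C(C)C)C2=O)[C@@]1(C)CCC(=O)O
F10 | step 11 | 12-acetate of target 20 | C=C(C)[C@@H]1CC(=O)C2=C(C(=O)C(OC(C)=O)=C(C(C)C)C2=O)[C@@]1(C)CCC(=O)OC
A1 | alternative 1 | (E)-1-(dimethylamino)-3-(tert-butyldimethylsilyloxy)buta-1,3-diene | CN(C)/C=C/C(=C)O[Si](C)(C)C(C)(C)C
A2 | alternative 1 | (E)-2,4-dimethylpenta-2,4-dienal | O=C/C(C)=C/C(C)=C
A3 | alternative 1 | endo cycloadduct: 4-(tert-butyldimethylsilyloxy)-2-(dimethylamino)-1-methyl-6-(prop-1-en-2-yl)cyclohex-3-ene-1-carbaldehyde | C=C(C)[C@@H]1CC(O[Si](C)(C)C(C)(C)C)=C[C@@H](N(C)C)[C@@]1(C)C=O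
A4 | alternative 2 | (1R,5R)-(+)-verbenone | CC1=CC(=O)[C@@H]2C[C@H]1C2(C)C
A5 | alternative 2 | 4-hydroxy-2-methoxy-3-(propan-2-yl)-4-(ring-B cyclohex-1-enyl)cyclobut-2-en-1-one (ring B with C7 silyl ether, C10 methyl and silyloxypropyl, C5 isopropenyl) | C=C(C)[C@@H]1CC(O[Si](C)(C)C(C)(C)C)C(C2(O)C(C(C)C)=C(OC)C2=O)=C[C@@]1(C)CCCO[Si](C)(C)C(C)(C)C
A6 | alternative 2 | 11,14-dihydroxy-12-methoxy-13-isopropyl arene (ring-C hydroquinone with C7 and C3 silyl ethers) | C=C(C)[C@@H]1CC(O[Si](C)(C)C(C)(C)C)c2c(O)c(C(C)C)c(OC)c(O)c2[C@@]1(C)CCCO[Si](C)(C)C(C)(C)C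
A7 | alternative 3 | pentacarbonyl[methoxy(ring-B cyclohex-1-enyl)methylidene]chromium, Cr(CO)5 carbene on C9 (ring B with C7 and C3 silyl ethers) | C=C(C)[C@@H]1CC(O[Si](C)(C)C(C)(C)C)C=C(C(OC)=[Cr](=C=O)(=C=O)(=C=O)(=C=O)=C=O)[C@@]1(C)CCCO[Si](C)(C)C(C)(C)C
A8 | alternative 3 | 3-methylbut-1-yne | C#CC(C)C
A9 | alternative 3 | 14-hydroxy-11-methoxy-13-isopropyl arene with C12 unsubstituted (C7 and C3 silyl ethers) | C=C(C)[C@@H]1CC(O[Si](C)(C)C(C)(C)C)c2c(O)c(C(C)C)cc(OC)c2[C@@]1(C)CCCO[Si](C)(C)C(C)(C)C
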